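**Strategy.** The route rests on cutting the bond between aromatic C6 and the benzylic carbon of the hexanoic acid chain. It exploits the free C5 phenol ortho to C6–H, the only unsubstituted carbon of the phloroglucinol ring: O5, C5, C6 and the chain carbons up to the carboxyl map onto a dihydrocoumarin. An NHC-catalysed oxidative [3+3] annulation of the fully substituted (2S,3S)-chromanone phenol with (E)-hex-2-enal forges the aryl–C bond, sets the R centre under catalyst control and closes a temporary δ-lactone; hydrolysis then unveils the acid. The phenol comes from (R)-3-hydroxybutanoate (C2), with C3 and the C8 prenyl placed by substrate control.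

Key step: step 7

Assumption: the sense of induction of the chiral catalysts (step 7 and the fallbacks) is assigned by analogy, not verified; in each case the antipode meant is the one that gives the stated face selectivity, and both antipodes are commercial.

**Step 1**
Reactants: 1 3,5-dimethoxyphenol; 2 tert-butyl (R)-3-hydroxybutanoate
Product: 3 tert-butyl (S)-3-(3,5-dimethoxyphenoxy)butanoate
Conditions: PPh3, DIAD, THF, 0 °C to rt
Reagents that add atoms: none
Why: Mitsunobu etherification of an acidic phenol with a secondary alcohol proceeds by SN2 at the activated carbinol carbon, so the bought (R) centre is inverted to the (S) aryl ether that becomes C2.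

**Step 2**
Reactants: 3 tert-butyl (S)-3-(3,5-dimethoxyphenoxy)butanoate
Product: 5 (S)-5,7-dimethoxy-2-methylchroman-4-one, via free acid 4 (not isolated)
Conditions: TFA, CH2Cl2, rt; then TFAA, 0 °C to rt
Reagents that add atoms: none
Why: TFA removes the tert-butyl ester and the mixed trifluoroacetic anhydride of acid 4 undergoes intramolecular Friedel–Crafts acylation at either of the two equivalent, doubly activated positions ortho to the ether oxygen, closing the chromanone without touching the C2 centre.

**Step 3**
Reactants: 5 (S)-5,7-dimethoxy-2-methylchroman-4-one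
Product: 7 (2S,3S)-5,7-dimethoxy-2,3-dimethylchroman-4-one, via lithium enolate 6 (not isolated)
Conditions: LDA, THF, −78 °C; then MeI, −78 to −30 °C
Reagents that add atoms: iodomethane, CI
Why: Kinetic enolate alkylation in which MeI enters the lithium enolate anti to the C2 methyl group, so the bought centre relays C3 to the trans (2S,3S) isomer, which should also be the more stable one.

**Step 4**
Reactants: 7 (2S,3S)-5,7-dimethoxy-2,3-dimethylchroman-4-one
Product: 8 (2S,3S)-5-hydroxy-7-methoxy-2,3-dimethylchroman-4-one
Conditions: BCl3, CH2Cl2, −78 to 0 °C; then H2O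
Reagents that add atoms: none
Why: Chelation-controlled Lewis acid ether cleavage, in which BCl3 bound to the C4 carbonyl cleaves only the peri C5 methyl ether and leaves the 7-OMe and the ring ether intact.

**Step 5**
Reactants: 8 (2S,3S)-5-hydroxy-7-methoxy-2,3-dimethylchroman-4-one; 9 3-methylbut-2-en-1-ol (prenol)
Product: 10 (2S,3S)-7-methoxy-2,3-dimethyl-5-(3-methylbut-2-enyloxy)chroman-4-one
Conditions: PPh3, DIAD, THF, 0 °C to rt
Reagents that add atoms: none
Why: Neutral Mitsunobu O-alkylation of the chelated phenol with a primary allylic alcohol avoids the basic conditions that could open the chromanone by retro-oxa-Michael reaction.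

**Step 6**
Reactants: 10 (2S,3S)-7-methoxy-2,3-dimethyl-5-(3-methylbut-2-enyloxy)chroman-4-one
Product: 13 (2S,3S)-5-hydroxy-7-methoxy-2,3-dimethyl-8-(3-methylbut-2-enyl)chroman-4-one, via ortho-dienone 11 (not isolated), via para-dienone 12 (not isolated)
Conditions: Eu(fod)3 (10 mol %), CHCl3, 60 °C, sealed tube
Reagents that add atoms: none
Why: Lanthanide-catalysed aromatic Claisen rearrangement to C6 followed by Cope rearrangement to C8 and enolisation (para-Claisen–Cope) should deliver the unrearranged prenyl group para to O5, the Eu(III) chelated at C4=O/O5 favouring the second [3,3] shift over enolisation of the ortho-dienone.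

**Step 7**
Reactants: 13 (2S,3S)-5-hydroxy-7-methoxy-2,3-dimethyl-8-(3-methylbut-2-enyl)chroman-4-one; 14 (E)-hex-2-enal
Product: 15 tricyclic δ-lactone: the chromanone 13 with O5 and C6 bridged by –C(=O)–CH2–CH(n-Pr)–, i.e. a fused (R)-4-propyl-3,4-dihydrocoumarin ring
Conditions: 2-mesityl-5a,10b-dihydro-4H,6H-indeno[2,1-b][1,2,4]triazolo[4,3-d][1,4]oxazin-2-ium chloride (one antipode, 15 mol %), 3,3',5,5'-tetra-tert-butyldiphenoquinone (DQ, 1.2 equiv), DABCO (0.5 equiv), 4 Å MS, toluene, rt
Reagents that add atoms: none
Why: The carbene adds to 14 and DQ oxidises the resulting enaminol (Breslow intermediate) to the (E)-α,β-unsaturated acyl azolium; the phenoxide of 13 attacks its β-carbon through C6 (directly, or by O5 addition and [3,3] shift), and the enol so formed tautomerises to an acyl azolium that O5 captures. This is the known NHC-catalysed oxidative [3+3] annulation of enals with naphthols, electron-rich phenols and enolised 1,3-dicarbonyls (acyl azolium Michael addition–lactonisation), here run on a fully substituted acylphloroglucinol. The δ-lactone ring (O5, C5, C6 and the three chain carbons) closes by 6-exo-trig attack of O5 on the acyl azolium carbonyl, which releases the carbene. The new benzylic centre is under catalyst control: the indane wall of the aminoindanol triazolium shields one face of the s-trans acyl azolium so that C6 adds to the Re face of C3 of the enal, which gives R, while the remote C2/C3 centres should exert no influence. Site selectivity is secured by the substrate, since C6 is the only unsubstituted ring carbon and the only position ortho to the single free OH, and O-acylation should not be a dead end because the aryl ester of this acidic, chelated phenol can re-enter the cycle as an acyl azolium precursor. Sub-stoichiometric amine base at rt should leave the epimerisable C3 and the C2–O bond intact.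

**Step 8**
Reactants: 15 tricyclic δ-lactone
Product: 16 (3R)-3-[(2S,3S)-5-hydroxy-7-methoxy-2,3-dimethyl-8-(3-methylbut-2-enyl)-4-oxochroman-6-yl]hexanoic acid (CNP0233409.1)
Conditions: LiOH, THF/H2O, 0 °C; then 1 M HCl to pH 3–4, 0 °C
Reagents that add atoms: lithium hydroxide, [Li+].[OH-] (its oxygen becomes the carboxyl OH)
Why: Saponification of the phenolic lactone (an aryl ester) is fast at 0 °C, and on acidification the liberated 5-OH is held in a hydrogen bond to the C4 carbonyl, which should disfavour relactonisation; no stereocentre is involved.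

**Compound list**
1 | 3,5-dimethoxyphenol | COc1cc(O)cc(OC)c1 | starting material
2 | tert-butyl (R)-3-hydroxybutanoate | C[C@@H](O)CC(=O)OC(C)(C)C | starting material
3 | tert-butyl (S)-3-(3,5-dimethoxyphenoxy)butanoate | C[C@H](Oc1cc(OC)cc(OC)c1)CC(=O)OC(C)(C)C | intermediate
4 | (S)-3-(3,5-dimethoxyphenoxy)butanoic acid | C[C@H](Oc1cc(OC)cc(OC)c1)CC(=O)O | intermediate (not isolated)
5 | (S)-5,7-dimethoxy-2-methylchroman-4-one | COc1cc(OC)c2c(c1)O[C@@H](C)CC2=O | intermediate
6 | lithium (S)-5,7-dimethoxy-2-methyl-2H-chromen-4-olate | COc1cc(OC)c2c(c1)O[C@@H](C)C=C2[O-].[Li+] | intermediate (not isolated)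
7 | (2S,3S)-5,7-dimethoxy-2,3-dimethylchroman-4-one (trans) | COc1cc(OC)c2c(c1)O[C@@H](C)[C@H](C)C2=O | intermediate
8 | (2S,3S)-5-hydroxy-7-methoxy-2,3-dimethylchroman-4-one | COc1cc(O)c2c(c1)O[C@@H](C)[C@H](C)C2=O | intermediate
9 | 3-methylbut-2-en-1-ol (prenol) | CC(C)=CCO | starting material
10 | (2S,3S)-7-methoxy-2,3-dimethyl-5-(3-methylbut-2-enyloxy)chroman-4-one | COc1cc(OCC=C(C)C)c2c(c1)O[C@@H](C)[C@H](C)C2=O | intermediate
11 | ortho-dienone: (2S,3S)-7-methoxy-2,3-dimethyl-6-(2-methylbut-3-en-2-yl)-2,3-dihydro-4H-chromene-4,5(6H)-dione (C6 epimers) | C=CC(C)(C)C1C(OC)=CC2=C(C1=O)C(=O)[C@@H](C)[C@H](C)O2 | intermediate (not isolated)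
12 | para-dienone: (2S,3S)-7-methoxy-2,3-dimethyl-8-(3-methylbut-2-enyl)-2,3-dihydro-4H-chromene-4,5(8H)-dione (C8 epimers) | CC(C)=CCC1C(OC)=CC(=O)C2=C1O[C@@H](C)[C@H](C)C2=O | intermediate (not isolated)
13 | (2S,3S)-5-hydroxy-7-methoxy-2,3-dimethyl-8-(3-methylbut-2-enyl)chroman-4-one | COc1cc(O)c2c(c1CC=C(C)C)O[C@@H](C)[C@H](C)C2=O | intermediate
14 | (E)-hex-2-enal | CCC/C=C/C=O | starting material
15 | tricyclic δ-lactone: (2S,3S)-7-methoxy-2,3-dimethyl-8-prenylchroman-4-one with O5–C(=O)–CH2–(R)-CH(n-Pr)–C6 bridge (fused (R)-4-propyl-3,4-dihydrocoumarin) | CCC[C@@H]1CC(=O)Oc2c1c(OC)c(CC=C(C)C)c1O[C@@H](C)[C@H](C)C(=O)c21 | intermediate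
16 | (3R)-3-[(2S,3S)-5-hydroxy-7-methoxy-2,3-dimethyl-8-(3-methylbut-2-enyl)-4-oxochroman-6-yl]hexanoic acid | CCC[C@H](CC(=O)O)c1c(O)c2c(c(CC=C(C)C)c1OC)O[C@@H](C)[C@H](C)C2=O | target

**Step count.** Total: 8 steps. Longest linear sequence: 8 steps (1 or 2 to 16).

**Steps most likely to fail**

Step 7 (key step). The acyl azolium may be too weak an electrophile for the chelated, acyl-deactivated phenol, so that only reversible O-acylation occurs. Facial selectivity with a β-alkyl enal may also be insufficient. The fallback changes the activation mode to iminium catalysis. It sets out from 13 and 14 with α,α-diphenylprolinol trimethylsilyl ether (antipode chosen for Re-face attack, 20 mol %) and benzoic acid in toluene at 0 °C. C6 should add in a Friedel–Crafts-type conjugate addition to the more electrophilic α,β-unsaturated iminium ion, and after hydrolysis the aldehyde is trapped by O5 as the lactol F1 (the 2-hydroxychroman analogue of 15, anomeric mixture). Oxidation of the lactol F1 (TEMPO, PhI(OAc)2, CH2Cl2, rt) comes back to the route at lactone 15.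

Step 6. Enolisation of the ortho-dienone may outrun the Cope shift, which would place a 1,1-dimethylallyl group on C6 and block the very position needed in step 7. The fallback installs the prenyl group by cross-coupling and sets out from 7, before the demethylation. Iodination (NIS, cat. TFA, MeCN, rt) should go to C8, the less hindered of the two free positions, giving the 8-iodo-5,7-dimethoxychromanone F2. Stille coupling with tributyl(3-methylbut-2-enyl)stannane (Pd(PPh3)4, DMF, 80 °C) should give the 8-prenyl-5,7-dimethoxychromanone F3. Peri-selective demethylation with BCl3 as in step 4 (CH2Cl2, −78 °C) comes back to the route at 13.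

Step 3. The lithium enolate may open by E1cB loss of the phenoxide, which erases the C2 centre on reclosure, and over-methylation to the 3,3-dimethyl compound may compete. The fallback builds both methyl groups in from the start and sets C2 by catalysis. It sets out from 1: acylation ortho to the OH with tigloyl chloride (BF3·OEt2, O-acylation then Fries rearrangement) should give the tigloyl phenol F4. A cinchona-alkaloid-catalysed intramolecular oxa-Michael addition (quinidine, or quinine if the sense is opposite; chlorobenzene, rt) should set C2 as S and give, by kinetic protonation, the cis-chromanone F5. Epimerisation at C3 (cat. DBU, toluene, rt) towards the trans isomer comes back to the route at 7, with residual cis isomer recycled.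

**Further compounds**
F1 | step 7 | lactol: 15 with the lactone C=O replaced by CH(OH) (fused (R)-2-hydroxy-4-propylchroman, anomeric mixture) | CCC[C@@H]1CC(O)Oc2c1c(OC)c(CC=C(C)C)c1O[C@@H](C)[C@H](C)C(=O)c21
F2 | step 6 | (2S,3S)-8-iodo-5,7-dimethoxy-2,3-dimethylchroman-4-one | COc1cc(OC)c2c(c1I)O[C@@H](C)[C@H](C)C2=O
F3 | step 6 | (2S,3S)-5,7-dimethoxy-2,3-dimethyl-8-(3-methylbut-2-enyl)chroman-4-one | COc1cc(OC)c2c(c1CC=C(C)C)O[C@@H](C)[C@H](C)C2=O
F4 | step 3 | (E)-1-(2-hydroxy-4,6-dimethoxyphenyl)-2-methylbut-2-en-1-one | C/C=C(\C)C(=O)c1c(O)cc(OC)cc1OC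
F5 | step 3 | (2S,3R)-5,7-dimethoxy-2,3-dimethylchroman-4-one (cis) | COc1cc(OC)c2c(c1)O[C@@H](C)[C@@H](C)C2=O
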